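## Retrosynthetic overview

1. Target **14** ⇐ **13**: exo-face epoxidation of the ring-B alkene of a bicyclo[3.3.1]nonenone (oxirane formed last).
2. **13** ⇐ **10**: methanol oxa-Michael / intramolecular aldol cascade on an o-quinol that carries the amido-aldehyde as a lactol (closes ring A, sets three stereocentres).
3. **10** ⇐ **8**: lactone-to-lactol reduction plus Stork–Danheiser 1,3-carbonyl transposition of a stable p-quinol-type vinylogous ester.
4. **8** ⇐ **5** ⇐ **1** + **2**: key C–C bond (carbinol carbon to CH2) by 1,2-addition of the β-zincated L-alanine ester to a carbonyl carbon of 2-methoxy-1,4-benzoquinone. This homoenolate is nucleophilic at the carbon that is electrophilic in an acrylate, so two normally electrophilic carbons are joined; the γ-lactone closes in the same pot.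
5. Ring order: ring B (carbocycle, bought as the quinone) → temporary spiro γ-lactone → ring A (aldol) → oxirane.

Assumption: compounds 1, 2 and 6 are bought as such, dimethyldioxirane is used as a titrated acetone solution, and the C5 epimer that accompanies 5 in step 1 can be removed on silica (the two are told apart by NOE).

## Route

Step 1
Reactants: 1 methyl (2R)-2-[(tert-butoxycarbonyl)amino]-3-iodopropanoate; 2 2-methoxycyclohexa-2,5-diene-1,4-dione
Product: 5 tert-butyl N-[(3S,5S)-6-methoxy-2,8-dioxo-1-oxaspiro[4.5]deca-6,9-dien-3-yl]carbamate, via zinc homoenolate 3 (not isolated), via iodozinc alkoxide adduct 4 (not isolated)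
Conditions: Zn (dust, I2-activated), LiCl, THF, 25 °C, used at once; then 2, MgCl2, THF, −30 °C to rt; cold 1 M HCl work-up; chromatography
Reagents that add atoms: none
Why: Proposed new method: the β-zincated alanine ester 3 is an amino-acid homoenolate and, made more nucleophilic by MgCl2, should add 1,2 to the C1 carbonyl of 2 (C4 is deactivated as a vinylogous ester carbonyl and the magnesium ion can chelate O1 and the neighbouring methoxy oxygen), after which alkoxide 4 closes the γ-lactone on its methyl ester; the closest known reactions are MgCl2-promoted additions of functionalised alkylzinc halides to ketones and the 1,2-additions of allyl- and Reformatsky-type zinc reagents to quinones that give p-quinols; C3 is carried over from L-serine-derived 1, while the spiro carbon C5 forms on a planar quinone without dependable 1,3-induction (close to 1:1 expected), so the step delivers (3S,5S)-5 only after chromatographic removal of the accompanying (3S,5R) epimer, which is discarded.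

Step 2
Reactants: 5 tert-butyl N-[(3S,5S)-6-methoxy-2,8-dioxo-1-oxaspiro[4.5]deca-6,9-dien-3-yl]carbamate; 6 (2E)-dodec-2-enoic acid
Product: 8 (2E)-N-[(3S,5S)-6-methoxy-2,8-dioxo-1-oxaspiro[4.5]deca-6,9-dien-3-yl]dodec-2-enamide, via ammonium trifluoroacetate 7 (not isolated)
Conditions: CF3CO2H, CH2Cl2, 0 °C, evaporate; then 6, EDC·HCl, HOBt (cat.), i-Pr2NEt (added last), CH2Cl2, 0 °C to rt
Reagents that add atoms: none
Why: Acidolysis of the Boc carbamate (the electron-poor p-quinol-type dienone lactone tolerates anhydrous acid) followed by carbodiimide amide coupling is standard; no stereocentre is touched, and because the amine is released from its salt only in the presence of the activated acid, acylation at 0 °C is expected to outrun the strained, reversible addition of the free amine to the dienone.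

Step 3
Reactants: 8 (2E)-N-[(3S,5S)-6-methoxy-2,8-dioxo-1-oxaspiro[4.5]deca-6,9-dien-3-yl]dodec-2-enamide
Product: 10 (2E)-N-[(3S,5S)-2-hydroxy-6-oxo-1-oxaspiro[4.5]deca-7,9-dien-3-yl]dodec-2-enamide, via reduced diol lactol 9 (not isolated)
Conditions: i-Bu2AlH (4.5 equiv), CH2Cl2, −78 °C; then 1 M HCl, THF, 0 °C, 10 min; crude used at once
Reagents that add atoms: water, O
Why: i-Bu2AlH reduces the lactone to the lactol and the vinylogous-ester carbonyl to the allylic alkoxide in one operation (the amide is protected as its aluminium amidate), and mild aqueous acid then triggers the Stork–Danheiser 1,3-carbonyl transposition (ionisation at C8 with water capture at the methoxy-bearing C6, or enol-ether hydrolysis followed by β-elimination of the C8 hydroxyl, both ending in loss of methanol and the same dienone), which places the ketone next to the carbinol carbon and unveils the reactive o-quinol only when it is needed; C3 and C5 are untouched and the lactol carbon is an inconsequential anomeric mixture.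

Step 4
Reactants: 10 (2E)-N-[(3S,5S)-2-hydroxy-6-oxo-1-oxaspiro[4.5]deca-7,9-dien-3-yl]dodec-2-enamide
Product: 13 (2E)-N-[(1S,2R,3S,5S,8R)-2,5-dihydroxy-8-methoxy-9-oxobicyclo[3.3.1]non-6-en-3-yl]dodec-2-enamide, via open hydroxy aldehyde 11 (not isolated), via oxa-Michael adduct 12 (not isolated)
Conditions: K2CO3 (0.3 equiv), MeOH (0.01 M), 0 °C to rt
Reagents that add atoms: methanol, CO
Why: Base-mediated oxa-Michael / intramolecular aldol cascade (the ring-closing mode known for gymnastatin-type tyrosine quinols): methoxide adds reversibly to the enone β-carbon and the enolate carbon attacks the tethered aldehyde on the opposite face (anti addition, so the methoxy group ends axial and anti to the new ring); the bridge can form only on the face bearing the side chain, and the (3S,5S) pairing places the amide equatorial, so C5 of 10 dictates C1 and C8 of 13; a potassium-bridged closed transition state holds the aldehyde oxygen syn to the enolate oxygen and gives the axial C2 alcohol cis to the amide; because bridgehead enolisation is forbidden, methanol cannot be lost again from the bicycle.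

Step 5
Reactants: 13 (2E)-N-[(1S,2R,3S,5S,8R)-2,5-dihydroxy-8-methoxy-9-oxobicyclo[3.3.1]non-6-en-3-yl]dodec-2-enamide
Product: 14 (2E)-N-[(1S,2S,4S,5S,6S,7R,8S)-1,7-dihydroxy-5-methoxy-10-oxo-3-oxatricyclo[4.3.1.0^{2,4}]decan-8-yl]dodec-2-enamide
Conditions: dimethyldioxirane, acetone, 0 °C
Reagents that add atoms: dimethyldioxirane, CC1(C)OO1
Why: Neutral epoxidation of the only non-conjugated alkene (the acyl-chain C=C is electron-poor); the endo face of the ring-B alkene is blocked by the endo hydrogen of the opposite ring as in other bicyclo[3.3.1]non-2-enes and the allylic tertiary hydroxyl can hydrogen-bond the oxidant, so oxygen should be delivered exo, cis to that hydroxyl and to the methoxy group, although the axial methoxy group on the same face makes this selectivity less than certain.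

## Compound list

1 | methyl (2R)-2-[(tert-butoxycarbonyl)amino]-3-iodopropanoate (Boc-3-iodo-L-alanine methyl ester) | CC(C)(C)OC(=O)N[C@@H](CI)C(=O)OC | starting material
2 | 2-methoxycyclohexa-2,5-diene-1,4-dione (2-methoxy-1,4-benzoquinone) | COC1=CC(=O)C=CC1=O | starting material
3 | [(2R)-2-[(tert-butoxycarbonyl)amino]-3-methoxy-3-oxopropyl]zinc iodide | CC(C)(C)OC(=O)N[C@@H](C[Zn]I)C(=O)OC | intermediate
4 | iodozinc alkoxide of methyl (2S)-2-[(tert-butoxycarbonyl)amino]-3-[(1S)-1-hydroxy-2-methoxy-4-oxocyclohexa-2,5-dien-1-yl]propanoate | CC(C)(C)OC(=O)N[C@@H](C[C@@]1(O[Zn]I)C(OC)=CC(=O)C=C1)C(=O)OC | intermediate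
5 | tert-butyl N-[(3S,5S)-6-methoxy-2,8-dioxo-1-oxaspiro[4.5]deca-6,9-dien-3-yl]carbamate | CC(C)(C)OC(=O)N[C@H]1C[C@@]2(OC1=O)C(OC)=CC(=O)C=C2 | intermediate
6 | (2E)-dodec-2-enoic acid | CCCCCCCCC/C=C/C(=O)O | starting material
7 | (3S,5S)-6-methoxy-2,8-dioxo-1-oxaspiro[4.5]deca-6,9-dien-3-aminium trifluoroacetate | [NH3+][C@H]1C[C@@]2(OC1=O)C(OC)=CC(=O)C=C2.[O-]C(=O)C(F)(F)F | intermediate
8 | (2E)-N-[(3S,5S)-6-methoxy-2,8-dioxo-1-oxaspiro[4.5]deca-6,9-dien-3-yl]dodec-2-enamide | CCCCCCCCC/C=C/C(=O)N[C@H]1C[C@@]2(OC1=O)C(OC)=CC(=O)C=C2 | intermediate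
9 | (2E)-N-[(3S,5S)-2,8-dihydroxy-6-methoxy-1-oxaspiro[4.5]deca-6,9-dien-3-yl]dodec-2-enamide (mixture at C2 and C8) | CCCCCCCCC/C=C/C(=O)N[C@H]1C[C@@]2(OC1O)C(OC)=CC(O)C=C2 | intermediate
10 | (2E)-N-[(3S,5S)-2-hydroxy-6-oxo-1-oxaspiro[4.5]deca-7,9-dien-3-yl]dodec-2-enamide (anomeric mixture) | CCCCCCCCC/C=C/C(=O)N[C@H]1C[C@@]2(OC1O)C(=O)C=CC=C2 | intermediate
11 | (2E)-N-[(2S)-1-[(1S)-1-hydroxy-6-oxocyclohexa-2,4-dien-1-yl]-3-oxopropan-2-yl]dodec-2-enamide | CCCCCCCCC/C=C/C(=O)N[C@@H](C[C@@]1(O)C(=O)C=CC=C1)C=O | intermediate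
12 | (2E)-N-[(2S)-1-[(1S,4S)-1-hydroxy-4-methoxy-6-oxocyclohex-2-en-1-yl]-3-oxopropan-2-yl]dodec-2-enamide (present as its potassium enolate) | CCCCCCCCC/C=C/C(=O)N[C@@H](C[C@@]1(O)C(=O)C[C@H](OC)C=C1)C=O | intermediate
13 | (2E)-N-[(1S,2R,3S,5S,8R)-2,5-dihydroxy-8-methoxy-9-oxobicyclo[3.3.1]non-6-en-3-yl]dodec-2-enamide | CCCCCCCCC/C=C/C(=O)N[C@H]1C[C@@]2(O)C(=O)[C@@H]([C@H]1O)[C@H](OC)C=C2 | intermediate
14 | (2E)-N-[(1S,2S,4S,5S,6S,7R,8S)-1,7-dihydroxy-5-methoxy-10-oxo-3-oxatricyclo[4.3.1.0^{2,4}]decan-8-yl]dodec-2-enamide | CCCCCCCCC/C=C/C(=O)N[C@H]1C[C@@]2(O)C(=O)[C@@H]([C@H]1O)[C@H](OC)[C@@H]1O[C@@H]12 | target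

## Step count and risks

Total step count: 5. Longest linear sequence: 5 steps (1 to 14).

The three steps most likely to fail are step 1, step 3 and step 4.

For step 1 the dangers are electron transfer from 3 to the quinone (hydroquinone formation), conjugate addition, or β-elimination of 3, on top of the missing control at C5. The fallback keeps the same zinc homoenolate but joins it to an sp2 carbon by cross-coupling and dearomatises afterwards. It sets out from 3: Negishi coupling with 4-bromo-3-methoxyphenol (Pd2(dba)3, SPhos, DMF, 50 °C) gives methyl (2S)-2-[(tert-butoxycarbonyl)amino]-3-(4-hydroxy-2-methoxyphenyl)propanoate F1. LiOH in THF–water then gives (2S)-2-[(tert-butoxycarbonyl)amino]-3-(4-hydroxy-2-methoxyphenyl)propanoic acid F2. PhI(OAc)2 in CF3CH2OH at 0 °C makes the carboxylate attack the ring carbon para to the phenol (oxidative spirolactonisation as practised on tyrosine), which comes back to the route at 5, again accompanied by its C5 epimer, which is removed on silica.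

For step 3 the dangers are over-reduction, a 1,2-shift in the dienyl cation instead of water capture, and Diels–Alder dimerisation of the o-quinol 10 before it is used. The fallback makes 10 without any transposition, by ortho-hydroxylative dearomatisation of an o-tyrosinal. It sets out from 3: Negishi coupling with 2-iodophenol (Pd2(dba)3, SPhos, DMF) gives methyl (2S)-2-[(tert-butoxycarbonyl)amino]-3-(2-hydroxyphenyl)propanoate F3. CF3CO2H followed by 6 and EDC·HCl gives methyl (2S)-2-[[(2E)-dodec-2-enoyl]amino]-3-(2-hydroxyphenyl)propanoate F4. i-Bu2AlH at −78 °C gives (2E)-N-[(2S)-1-(2-hydroxyphenyl)-3-oxopropan-2-yl]dodec-2-enamide F5. Stabilised IBX in THF then delivers oxygen to the alkyl-bearing ortho carbon and comes back to the route at 10. Here 10 is formed together with its C5 epimer, and only the (5S) compound, separated quickly on silica, is taken into step 4.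

For step 4 the dangers are 1,6-addition of methoxide followed by aldol at the same carbon (a regioisomeric bicycle), dimerisation of 10, or the wrong epimer at the new carbinol. The fallback separates the two events so that the dienone disappears first under acid and the C–C bond is made afterwards from a kinetic lithium enolate. It sets out from 10: camphorsulfonic acid in MeOH at 0 °C adds methanol to the enone and converts the lactol into its methyl acetal, giving (2E)-N-[(3S,5S,8S)-2,8-dimethoxy-6-oxo-1-oxaspiro[4.5]dec-9-en-3-yl]dodec-2-enamide F6 (the C8 epimer, if formed, is recycled by retro-addition). Aqueous acetic acid in THF frees the lactol, giving (2E)-N-[(3S,5S,8S)-2-hydroxy-8-methoxy-6-oxo-1-oxaspiro[4.5]dec-9-en-3-yl]dodec-2-enamide F7. LiN(SiMe3)2 in THF at −78 °C then closes ring A through a lithium-chelated aldol and comes back to the route at 13.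

## Further compounds

F1 | step 1 | methyl (2S)-2-[(tert-butoxycarbonyl)amino]-3-(4-hydroxy-2-methoxyphenyl)propanoate | CC(C)(C)OC(=O)N[C@@H](Cc1ccc(O)cc1OC)C(=O)OC
F2 | step 1 | (2S)-2-[(tert-butoxycarbonyl)amino]-3-(4-hydroxy-2-methoxyphenyl)propanoic acid | CC(C)(C)OC(=O)N[C@@H](Cc1ccc(O)cc1OC)C(=O)O
F3 | step 3 | methyl (2S)-2-[(tert-butoxycarbonyl)amino]-3-(2-hydroxyphenyl)propanoate | CC(C)(C)OC(=O)N[C@@H](Cc1ccccc1O)C(=O)OC
F4 | step 3 | methyl (2S)-2-[[(2E)-dodec-2-enoyl]amino]-3-(2-hydroxyphenyl)propanoate | CCCCCCCCC/C=C/C(=O)N[C@@H](Cc1ccccc1O)C(=O)OC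
F5 | step 3 | (2E)-N-[(2S)-1-(2-hydroxyphenyl)-3-oxopropan-2-yl]dodec-2-enamide | CCCCCCCCC/C=C/C(=O)N[C@@H](Cc1ccccc1O)C=O
F6 | step 4 | (2E)-N-[(3S,5S,8S)-2,8-dimethoxy-6-oxo-1-oxaspiro[4.5]dec-9-en-3-yl]dodec-2-enamide | CCCCCCCCC/C=C/C(=O)N[C@H]1C[C@@]2(OC1OC)C(=O)C[C@H](OC)C=C2
F7 | step 4 | (2E)-N-[(3S,5S,8S)-2-hydroxy-8-methoxy-6-oxo-1-oxaspiro[4.5]dec-9-en-3-yl]dodec-2-enamide | CCCCCCCCC/C=C/C(=O)N[C@H]1C[C@@]2(OC1O)C(=O)C[C@H](OC)C=C2
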